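**Plan**

1. Cuts (core numbered as bicyclo[7.2.0]undecane: C1/C9 ring fusion, C8 methylidene carbon, C11 quaternary; dioxine carbons C3′–C6′): the epoxide goes back to the C4=C5 E-olefin; the dioxinol to an open hydroperoxy enone and then to an aldehyde plus an iodoalkenyl epoxide (bond C3′–C4′); the ring-fusion bond C1–C9 is then cut, and the resulting 11-membered ring is cut at C8–C9 and at C1–C11.
2. Forward: (E)-geranylacetone becomes a C10 aldehyde carrying an enol triflate; C11 is made by iridium-catalysed hydroxyprenylation with isoprene monoxide; an intramolecular Heck reaction closes the 11-membered ring as a 1,3-diene; 1,4-hydrostannation turns the diene into an allylstannane; one transannular bond formation then makes the cyclobutane and the nine-membered ring together; side chain, dioxinol and epoxide follow.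
3. Enabling feature: C9 is flanked by the methylidene-bearing C8, so it can be the γ-carbon of an allylstannane C9=C8–CH2–SnBu3 that regenerates the methylidene, and C1 is a secondary carbon 1,4 to it; without the C1–C9 bond, cyclobutane and cyclononene are one humulene-type 11-membered ring (C1…C11) with E olefins, the ring of the presumed biosynthesis.
4. Stereochemistry: C11 from the chiral iridium catalyst; C1 from CBS reduction followed by inversion in the key step; C9 from the trans-selective transannular closure; C6′ from (S)-2-methylglycidol with inversion on perhydrolysis; C3′ (hemiketal) thermodynamic; the epoxide from the substrate-controlled face of the E-olefin.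

Key step: step 10

Assumption 1: the (S)-Tol-BINAP-modified iridium catalyst of step 4 is taken to give the (9R,10R)-diol; if the sense of induction is the opposite, the (R)-ligand is used and nothing else changes.
Assumption 2: the hemiketal carbon of the dioxinol epimerises through the open hydroperoxy enone, and the configuration of the target is taken to be the one favoured at equilibrium.

**Route**

Step 1
Reactants: 1 (E)-geranylacetone, (5E)-6,10-dimethylundeca-5,9-dien-2-one
Product: 2 (5E)-6,10-dimethylundeca-1,5,9-trien-2-yl trifluoromethanesulfonate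
Conditions: LiN(i-Pr)2, THF, −78 °C; then PhNTf2, −78 → 0 °C
Reagents that add atoms: N-phenylbis(trifluoromethanesulfonimide), O=S(=O)(N(c1ccccc1)S(=O)(=O)C(F)(F)F)C(F)(F)F
Why: Kinetic deprotonation of the methyl ketone on the methyl side and O-sulfonylation of the enolate (enol triflate formation) should give the 2-triflyloxy-1-alkene that later becomes C8 with its methylidene carbon, without forming a stereocentre.

Step 2
Reactants: 2 (5E)-6,10-dimethylundeca-1,5,9-trien-2-yl trifluoromethanesulfonate
Product: 4 (5E)-8-(3,3-dimethyloxiran-2-yl)-6-methylocta-1,5-dien-2-yl trifluoromethanesulfonate, via bromohydrin 3 (not isolated)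
Conditions: NBS, THF/H2O, 0 °C; then DBU, CH2Cl2, 0 °C → rt
Reagents that add atoms: water, O
Why: Terminal-selective bromohydrin formation and base-induced ring closure should epoxidise the least hindered, most electron-rich trisubstituted olefin while the internal olefin and the electron-poor enol triflate stay intact, and the racemic oxirane centre is removed in step 3.

Step 3
Reactants: 4 (5E)-8-(3,3-dimethyloxiran-2-yl)-6-methylocta-1,5-dien-2-yl trifluoromethanesulfonate
Product: 5 (5E)-6-methyl-9-oxonona-1,5-dien-2-yl trifluoromethanesulfonate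
Conditions: HIO4·2H2O, THF/Et2O, 0 °C
Reagents that add atoms: none
Why: Acid-promoted opening of the epoxide to the glycol and periodate glycol cleavage in one operation should release acetone and the aldehyde without touching the olefin or the enol triflate.

Step 4
Reactants: 5 (5E)-6-methyl-9-oxonona-1,5-dien-2-yl trifluoromethanesulfonate; 6 2-methyl-2-vinyloxirane (isoprene monoxide, racemic)
Product: 7 (5E,9R,10R)-9-hydroxy-10-(hydroxymethyl)-6,10-dimethyldodeca-1,5,11-trien-2-yl trifluoromethanesulfonate
Conditions: [Ir(cod)Cl]2 (2.5 mol %), (S)-Tol-BINAP (5 mol %), 4-cyano-3-nitrobenzoic acid (10 mol %), K3PO4 (5 mol %), 2-propanol (2 equiv), THF, 60 °C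
Reagents that add atoms: none
Why: In this iridium-catalysed transfer-hydrogenative carbonyl tert-(hydroxy)prenylation the catalyst opens 6 to a π-allyl that adds through its substituted terminus to the aldehyde in a closed chair transition state, so that the quaternary centre (later C11, R) is set by the ligand together with an anti-related carbinol, the alkenyl triflate being expected to be as inert toward the catalyst as aryl halides are.

Step 5
Reactants: 7 (5E,9R,10R)-9-hydroxy-10-(hydroxymethyl)-6,10-dimethyldodeca-1,5,11-trien-2-yl trifluoromethanesulfonate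
Product: 8 (5E,9R,10R)-10-({[tert-butyl(diphenyl)silyl]oxy}methyl)-9-hydroxy-6,10-dimethyldodeca-1,5,11-trien-2-yl trifluoromethanesulfonate
Conditions: TBDPSCl, imidazole, CH2Cl2, 0 °C → rt
Reagents that add atoms: tert-butyl(chloro)diphenylsilane, CC(C)(C)[Si](Cl)(c1ccccc1)c1ccccc1
Why: Silylation should take the primary hydroxyl in preference to the more hindered secondary one flanked by the quaternary carbon, and the bulky non-participating ether later serves as the handle for the side chain.

Step 6
Reactants: 8 (5E,9R,10R)-10-({[tert-butyl(diphenyl)silyl]oxy}methyl)-9-hydroxy-6,10-dimethyldodeca-1,5,11-trien-2-yl trifluoromethanesulfonate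
Product: 9 (5E,10R)-10-({[tert-butyl(diphenyl)silyl]oxy}methyl)-6,10-dimethyl-9-oxododeca-1,5,11-trien-2-yl trifluoromethanesulfonate
Conditions: Dess–Martin periodinane, CH2Cl2, 0 °C → rt
Reagents that add atoms: none
Why: Dess–Martin oxidation erases the carbinol centre from step 4, whose configuration is the opposite of the one an invertive ring closure needs, and cannot epimerise the adjacent quaternary centre.

Step 7
Reactants: 9 (5E,10R)-10-({[tert-butyl(diphenyl)silyl]oxy}methyl)-6,10-dimethyl-9-oxododeca-1,5,11-trien-2-yl trifluoromethanesulfonate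
Product: 10 (5E,9S,10R)-10-({[tert-butyl(diphenyl)silyl]oxy}methyl)-9-hydroxy-6,10-dimethyldodeca-1,5,11-trien-2-yl trifluoromethanesulfonate
Conditions: (R)-2-methyl-CBS-oxazaborolidine (0.5 equiv), catecholborane, toluene, −78 °C
Reagents that add atoms: none
Why: In this Corey–Bakshi–Shibata reduction the ketone lies between a quaternary carbon (large) and a methylene (small), so the (R)-oxazaborolidine should deliver hydride under reagent control to give the (S)-carbinol (later C1), and catecholborane at low temperature spares the alkenes.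

Step 8
Reactants: 10 (5E,9S,10R)-10-({[tert-butyl(diphenyl)silyl]oxy}methyl)-9-hydroxy-6,10-dimethyldodeca-1,5,11-trien-2-yl trifluoromethanesulfonate
Product: 11 (1S,2R,3E,8E)-2-({[tert-butyl(diphenyl)silyl]oxy}methyl)-2,9-dimethyl-5-methylidenecycloundeca-3,8-dien-1-ol
Conditions: Pd(OAc)2 (10 mol %), PPh3 (20 mol %), K2CO3, DMF (0.002 M), 80 °C
Reagents that add atoms: none
Why: In this intramolecular Heck reaction zerovalent palladium inserts into the alkenyl triflate, the monosubstituted vinyl group is carbopalladated at its unhindered terminus (11-endo closure) and β-hydride elimination can only occur toward the new bond because the other neighbour is quaternary, which should give the E-configured 1,3-diene of a humulene-type ring without a new stereocentre.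

Step 9
Reactants: 11 (1S,2R,3E,8E)-2-({[tert-butyl(diphenyl)silyl]oxy}methyl)-2,9-dimethyl-5-methylidenecycloundeca-3,8-dien-1-ol
Product: 12 (1S,2R,4Z,8E)-2-({[tert-butyl(diphenyl)silyl]oxy}methyl)-2,9-dimethyl-5-[(tributylstannyl)methyl]cycloundeca-4,8-dien-1-ol
Conditions: Bu3SnH (slow addition), Pd(PPh3)4 (3 mol %), THF, 0 °C → rt
Reagents that add atoms: tributyltin hydride, CCCC[SnH](CCCC)CCCC
Why: Palladium-catalysed 1,4-hydrostannation of the cisoid 1,3-diene should place hydrogen on the ring terminus next to the quaternary carbon and tin on the unhindered exocyclic CH2, giving the 2-alkenylstannane whose ring carbons are trans across the new trisubstituted double bond while the free hydroxyl is tolerated.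

Step 10
Reactants: 12 (1S,2R,4Z,8E)-2-({[tert-butyl(diphenyl)silyl]oxy}methyl)-2,9-dimethyl-5-[(tributylstannyl)methyl]cycloundeca-4,8-dien-1-ol
Product: 14 (1S,4E,9R,11S)-11-({[tert-butyl(diphenyl)silyl]oxy}methyl)-4,11-dimethyl-8-methylidenebicyclo[7.2.0]undec-4-ene, via triflate 13 (not isolated)
Conditions: Tf2O (1.05 equiv), 2,6-di-tert-butyl-4-methylpyridine, CH2Cl2 (dilute), −78 °C; then −78 → −20 °C
Reagents that add atoms: none
Why: Proposed new method: O-triflation at −78 °C gives the secondary triflate 13, which on warming should ionise with anchimeric assistance from the transannular allylstannane, C9 attacking C1 from the rear while the β-stannyl cation at C8 collapses to the exocyclic methylidene with loss of Bu3SnOTf (intramolecular SE2′ on an SN2-like, loosely bound carbon). The closest known reaction types are allylmetal-terminated cation–olefin cyclisations, the π-assisted transannular solvolysis of medium-ring sulfonates and the acid-promoted closure of humulene to caryophyllane-type cations, and the step copies the presumed biosynthetic humulyl-to-caryophyllenyl cyclisation. The cyclobutane closes 4-exo-trig with respect to the allylstannane double bond, and the nine-membered ring arises at the same moment by transannular contraction of the 11-membered ring (formally 9-endo-trig). C1 is set by inversion of the carbinol installed in step 7 and C9 by the crossed conformer in which the E-configured allylstannane lies behind the C1–O bond, which should lead to the trans ring fusion because a cis-fused E-cyclononene is far more strained; C11 is a spectator. The step needs π-participation to outrun 1,2-shift from C11 and loss of triflic acid, which the high nucleophilicity of the allylstannane, its 1,4 proximity to C1, the hindered non-nucleophilic base and the low temperature are meant to secure, and tin on the future methylidene carbon fixes the regiochemistry (attack through C9, not C8) and ends the cascade before the C4=C5 olefin can add.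

Step 11
Reactants: 14 (1S,4E,9R,11S)-11-({[tert-butyl(diphenyl)silyl]oxy}methyl)-4,11-dimethyl-8-methylidenebicyclo[7.2.0]undec-4-ene
Product: 15 [(1S,4E,9R,11S)-4,11-dimethyl-8-methylidenebicyclo[7.2.0]undec-4-en-11-yl]methanol
Conditions: TBAF, THF, 40 °C
Reagents that add atoms: none
Why: Fluoride-induced desilylation should free the neopentyl primary alcohol under non-acidic conditions that leave the acid-sensitive diene and all stereocentres untouched.

Step 12
Reactants: 15 [(1S,4E,9R,11S)-4,11-dimethyl-8-methylidenebicyclo[7.2.0]undec-4-en-11-yl]methanol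
Product: 16 (1S,4E,9R,11S)-4,11-dimethyl-8-methylidenebicyclo[7.2.0]undec-4-ene-11-carbaldehyde
Conditions: Dess–Martin periodinane, pyridine, CH2Cl2, 0 °C
Reagents that add atoms: none
Why: Buffered Dess–Martin oxidation should give the non-enolisable aldehyde without acid-induced transannular reactions of the strained ring olefin.

Step 13
Reactants: 17 (S)-2-methylglycidol, [(2S)-2-methyloxiran-2-yl]methanol
Product: 19 (2S)-2-[(E)-2-iodoethenyl]-2-methyloxirane, via epoxy aldehyde 18 (not isolated)
Conditions: Pr4N[RuO4] (5 mol %), 4-methylmorpholine N-oxide, 4 Å molecular sieves, CH2Cl2, 0 °C; filtered solution used directly; then CrCl2, CHI3, THF, 0 °C → rt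
Reagents that add atoms: iodoform, IC(I)I
Why: Ley–Griffith oxidation to the volatile, non-enolisable epoxy aldehyde and Takai olefination, which should give the E-iodoalkene, carry the quaternary oxirane stereocentre of the chiral-pool alcohol through unchanged.

Step 14
Reactants: 16 (1S,4E,9R,11S)-4,11-dimethyl-8-methylidenebicyclo[7.2.0]undec-4-ene-11-carbaldehyde; 19 (2S)-2-[(E)-2-iodoethenyl]-2-methyloxirane
Product: 20 (2E)-1-[(1S,4E,9R,11S)-4,11-dimethyl-8-methylidenebicyclo[7.2.0]undec-4-en-11-yl]-3-[(2S)-2-methyloxiran-2-yl]prop-2-en-1-ol (both carbinol epimers)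
Conditions: CrCl2, NiCl2 (2 mol %), DMSO, rt
Reagents that add atoms: none
Why: The Nozaki–Hiyama–Kishi reaction should add the alkenylchromium species chemoselectively to the hindered aldehyde with retention of the E geometry while tolerating the epoxide and the olefins, and the carbinol centre formed without control is removed in step 15.

Step 15
Reactants: 20 (2E)-1-[(1S,4E,9R,11S)-4,11-dimethyl-8-methylidenebicyclo[7.2.0]undec-4-en-11-yl]-3-[(2S)-2-methyloxiran-2-yl]prop-2-en-1-ol
Product: 21 (2E)-1-[(1S,4E,9R,11S)-4,11-dimethyl-8-methylidenebicyclo[7.2.0]undec-4-en-11-yl]-3-[(2S)-2-methyloxiran-2-yl]prop-2-en-1-one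
Conditions: Dess–Martin periodinane, pyridine, CH2Cl2, 0 °C
Reagents that add atoms: none
Why: Dess–Martin oxidation of the allylic alcohol should give the E-enone and removes the stereo-random carbinol.

Step 16
Reactants: 21 (2E)-1-[(1S,4E,9R,11S)-4,11-dimethyl-8-methylidenebicyclo[7.2.0]undec-4-en-11-yl]-3-[(2S)-2-methyloxiran-2-yl]prop-2-en-1-one
Product: 22 (2E,4R)-4-hydroperoxy-5-hydroxy-4-methyl-1-[(1S,4E,9R,11S)-4,11-dimethyl-8-methylidenebicyclo[7.2.0]undec-4-en-11-yl]pent-2-en-1-one
Conditions: H2O2 (anhydrous solution in Et2O, excess), H3PMo12O40 (2 mol %), Et2O, 0 °C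
Reagents that add atoms: hydrogen peroxide, OO
Why: In this acid-catalysed perhydrolysis of an epoxide, hydrogen peroxide should open the oxirane at its tertiary allylic carbon with inversion, so that the (S)-epoxide gives the (R)-hydroperoxide, the E geometry excluding participation by the carbonyl oxygen and the short, cold contact being meant to spare the strained ring olefin.

Step 17
Reactants: 22 (2E,4R)-4-hydroperoxy-5-hydroxy-4-methyl-1-[(1S,4E,9R,11S)-4,11-dimethyl-8-methylidenebicyclo[7.2.0]undec-4-en-11-yl]pent-2-en-1-one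
Product: 24 (3R,6R)-3-[(1S,4E,9R,11S)-4,11-dimethyl-8-methylidenebicyclo[7.2.0]undec-4-en-11-yl]-6-(hydroxymethyl)-6-methyl-3,6-dihydro-1,2-dioxin-3-ol, via Z-enone 23 (not isolated)
Conditions: hν (365 nm), MeCN, 10 °C
Reagents that add atoms: none
Why: Photochemical E-to-Z isomerisation of the enone followed by spontaneous 6-exo-trig addition of the hydroperoxide to the ketone (ring–chain tautomerism) should drain the photoequilibrium into the cyclic peroxy-hemiketal, whose hemiketal centre settles under thermodynamic control.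

Step 18
Reactants: 24 (3R,6R)-3-[(1S,4E,9R,11S)-4,11-dimethyl-8-methylidenebicyclo[7.2.0]undec-4-en-11-yl]-6-(hydroxymethyl)-6-methyl-3,6-dihydro-1,2-dioxin-3-ol
Product: 25 CNP0273942.1, (3R,6R)-3-[(1S,4S,6S,10R,12S)-4,12-dimethyl-9-methylidene-5-oxatricyclo[8.2.0.0(4,6)]dodecan-12-yl]-6-(hydroxymethyl)-6-methyl-3,6-dihydro-1,2-dioxin-3-ol
Conditions: dimethyldioxirane (acetone solution, 1.05 equiv), CH2Cl2, −40 °C
Reagents that add atoms: dimethyldioxirane, CC1(C)OO1
Why: Epoxidation of the strained E-trisubstituted ring olefin, by far the most nucleophilic double bond, should occur on the exposed face of the predominant ring conformer, the substrate-controlled preference that caryophyllene shows toward peracids, to give the (4S,6S)-epoxide.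

**Compound list**

1 | (E)-geranylacetone, (5E)-6,10-dimethylundeca-5,9-dien-2-one | CC(=O)CC/C=C(\C)CCC=C(C)C | starting material
2 | (5E)-6,10-dimethylundeca-1,5,9-trien-2-yl trifluoromethanesulfonate | C=C(OS(=O)(=O)C(F)(F)F)CC/C=C(\C)CCC=C(C)C | intermediate
3 | (5E)-9-bromo-10-hydroxy-6,10-dimethylundeca-1,5-dien-2-yl trifluoromethanesulfonate (racemic bromohydrin, not isolated) | C=C(OS(=O)(=O)C(F)(F)F)CC/C=C(\C)CCC(Br)C(C)(C)O | intermediate
4 | (5E)-8-(3,3-dimethyloxiran-2-yl)-6-methylocta-1,5-dien-2-yl trifluoromethanesulfonate (racemic) | C=C(OS(=O)(=O)C(F)(F)F)CC/C=C(\C)CCC1OC1(C)C | intermediate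
5 | (5E)-6-methyl-9-oxonona-1,5-dien-2-yl trifluoromethanesulfonate | C=C(OS(=O)(=O)C(F)(F)F)CC/C=C(\C)CCC=O | intermediate
6 | 2-methyl-2-vinyloxirane (isoprene monoxide, racemic) | C=CC1(C)CO1 | starting material
7 | (5E,9R,10R)-9-hydroxy-10-(hydroxymethyl)-6,10-dimethyldodeca-1,5,11-trien-2-yl trifluoromethanesulfonate | O[C@H](CC/C(C)=C/CCC(=C)OS(=O)(=O)C(F)(F)F)[C@@](C)(CO)C=C | intermediate
8 | (5E,9R,10R)-10-({[tert-butyl(diphenyl)silyl]oxy}methyl)-9-hydroxy-6,10-dimethyldodeca-1,5,11-trien-2-yl trifluoromethanesulfonate | O[C@H](CC/C(C)=C/CCC(=C)OS(=O)(=O)C(F)(F)F)[C@@](C)(CO[Si](c1ccccc1)(c1ccccc1)C(C)(C)C)C=C | intermediate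
9 | (5E,10R)-10-({[tert-butyl(diphenyl)silyl]oxy}methyl)-6,10-dimethyl-9-oxododeca-1,5,11-trien-2-yl trifluoromethanesulfonate | O=C(CC/C(C)=C/CCC(=C)OS(=O)(=O)C(F)(F)F)[C@@](C)(CO[Si](c1ccccc1)(c1ccccc1)C(C)(C)C)C=C | intermediate
10 | (5E,9S,10R)-10-({[tert-butyl(diphenyl)silyl]oxy}methyl)-9-hydroxy-6,10-dimethyldodeca-1,5,11-trien-2-yl trifluoromethanesulfonate | O[C@@H](CC/C(C)=C/CCC(=C)OS(=O)(=O)C(F)(F)F)[C@@](C)(CO[Si](c1ccccc1)(c1ccccc1)C(C)(C)C)C=C | intermediate
11 | (1S,2R,3E,8E)-2-({[tert-butyl(diphenyl)silyl]oxy}methyl)-2,9-dimethyl-5-methylidenecycloundeca-3,8-dien-1-ol | O[C@H]1CC/C(C)=C/CCC(=C)/C=C/[C@]1(C)CO[Si](c2ccccc2)(c2ccccc2)C(C)(C)C | intermediate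
12 | (1S,2R,4Z,8E)-2-({[tert-butyl(diphenyl)silyl]oxy}methyl)-2,9-dimethyl-5-[(tributylstannyl)methyl]cycloundeca-4,8-dien-1-ol | O[C@H]1CC/C(C)=C/CC/C(C[Sn](CCCC)(CCCC)CCCC)=C/C[C@]1(C)CO[Si](c2ccccc2)(c2ccccc2)C(C)(C)C | intermediate
13 | trifluoromethanesulfonate of 12 at the ring hydroxyl (not isolated) | FC(F)(F)S(=O)(=O)O[C@H]1CC/C(C)=C/CC/C(C[Sn](CCCC)(CCCC)CCCC)=C/C[C@]1(C)CO[Si](c2ccccc2)(c2ccccc2)C(C)(C)C | intermediate
14 | (1S,4E,9R,11S)-11-({[tert-butyl(diphenyl)silyl]oxy}methyl)-4,11-dimethyl-8-methylidenebicyclo[7.2.0]undec-4-ene | C=C1CC/C=C(\C)CC[C@H]2[C@H]1C[C@]2(C)CO[Si](c3ccccc3)(c3ccccc3)C(C)(C)C | intermediate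
15 | [(1S,4E,9R,11S)-4,11-dimethyl-8-methylidenebicyclo[7.2.0]undec-4-en-11-yl]methanol | C=C1CC/C=C(\C)CC[C@H]2[C@H]1C[C@]2(C)CO | intermediate
16 | (1S,4E,9R,11S)-4,11-dimethyl-8-methylidenebicyclo[7.2.0]undec-4-ene-11-carbaldehyde | C=C1CC/C=C(\C)CC[C@H]2[C@H]1C[C@]2(C)C=O | intermediate
17 | (S)-2-methylglycidol, [(2S)-2-methyloxiran-2-yl]methanol | OC[C@@]1(C)CO1 | starting material
18 | (2R)-2-methyloxirane-2-carbaldehyde (not isolated) | O=C[C@@]1(C)CO1 | intermediate
19 | (2S)-2-[(E)-2-iodoethenyl]-2-methyloxirane | I/C=C/[C@@]1(C)CO1 | intermediate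
20 | (2E)-1-[(1S,4E,9R,11S)-4,11-dimethyl-8-methylidenebicyclo[7.2.0]undec-4-en-11-yl]-3-[(2S)-2-methyloxiran-2-yl]prop-2-en-1-ol (both carbinol epimers) | C=C1CC/C=C(\C)CC[C@H]2[C@H]1C[C@]2(C)C(O)/C=C/[C@@]3(C)CO3 | intermediate
21 | (2E)-1-[(1S,4E,9R,11S)-4,11-dimethyl-8-methylidenebicyclo[7.2.0]undec-4-en-11-yl]-3-[(2S)-2-methyloxiran-2-yl]prop-2-en-1-one | C=C1CC/C=C(\C)CC[C@H]2[C@H]1C[C@]2(C)C(=O)/C=C/[C@@]3(C)CO3 | intermediate
22 | (2E,4R)-4-hydroperoxy-5-hydroxy-4-methyl-1-[(1S,4E,9R,11S)-4,11-dimethyl-8-methylidenebicyclo[7.2.0]undec-4-en-11-yl]pent-2-en-1-one | C=C1CC/C=C(\C)CC[C@H]2[C@H]1C[C@]2(C)C(=O)/C=C/[C@](C)(CO)OO | intermediate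
23 | (2Z,4R)-4-hydroperoxy-5-hydroxy-4-methyl-1-[(1S,4E,9R,11S)-4,11-dimethyl-8-methylidenebicyclo[7.2.0]undec-4-en-11-yl]pent-2-en-1-one (not isolated) | C=C1CC/C=C(\C)CC[C@H]2[C@H]1C[C@]2(C)C(=O)/C=C\[C@](C)(CO)OO | intermediate
24 | (3R,6R)-3-[(1S,4E,9R,11S)-4,11-dimethyl-8-methylidenebicyclo[7.2.0]undec-4-en-11-yl]-6-(hydroxymethyl)-6-methyl-3,6-dihydro-1,2-dioxin-3-ol | C=C1CC/C=C(\C)CC[C@H]2[C@H]1C[C@]2(C)[C@@]3(O)C=C[C@](C)(CO)OO3 | intermediate
25 | CNP0273942.1, (3R,6R)-3-[(1S,4S,6S,10R,12S)-4,12-dimethyl-9-methylidene-5-oxatricyclo[8.2.0.0(4,6)]dodecan-12-yl]-6-(hydroxymethyl)-6-methyl-3,6-dihydro-1,2-dioxin-3-ol | C=C1CC[C@@H]2O[C@@]2(C)CC[C@H]2[C@H]1C[C@]2(C)[C@@]1(O)C=C[C@](C)(CO)OO1 | target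

**Step count and risks**

Total step count: 18. Longest linear sequence: 17 steps (steps 1–12 and 14–18; step 13 makes the side-chain fragment).

Steps most likely to fail:

Step 10 (the step beyond known chemistry). The triflate may ionise with a 1,2-shift of a group from C11, or lose triflic acid toward the ring, before the allylstannane engages; the anhydride may also sulfonylate the allylstannane. Fallback, from 12 back to 14, by a Barton–McCombie-type radical generation joined to a Keck radical allylation run within the ring. Alcohol 12 is converted with NaH, CS2 and then MeI (THF, 0 °C) into the S-methyl xanthate F1. Irradiation of F1 with hexabutylditin in dilute benzene at 80 °C should generate the C1 radical, which adds to C9 (transannular 4-exo-trig) and expels the tributylstannyl radical from the neighbouring carbon, so that the methylidene and 14 form directly. No hydrogen donor is present, and loss of tin should be much faster than reopening of the cyclobutylcarbinyl radical. The ring fusion would then rest on the lower strain of the trans junction and on the ring chain turning away from the silyloxymethyl group on C11, not on inversion.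

Step 16. Under peroxide and heteropoly acid the strained C4=C5 olefin may be epoxidised or protonated with transannular cyclisation, and partial ionisation at the tertiary allylic carbon may erode the configuration at C6′. Fallback, from 16 and 19 back to 22, moves the perhydrolysis to the small fragment and joins the pieces by an aldol condensation. Aldehyde 16 is converted with MeMgBr into methyl carbinol F2 and by Dess–Martin oxidation into methyl ketone F3. Separately, 19 is opened under the conditions of step 16 to hydroperoxy alcohol F4, silylated (Et3SiOTf, 2,6-lutidine) to the bis(triethylsilyl) derivative F5 and ozonised (O3, CH2Cl2, −78 °C; Me2S) to peroxy aldehyde F6. The lithium enolate of F3 (LiN(i-Pr)2, THF, −78 °C) should add to F6 to give aldol adduct F7. Dehydration (MsCl, Et3N; then DBU) gives the protected E-enone F8, and HF·pyridine removes both silyl groups to give 22.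

Step 8. Intermolecular coupling, or reduction or hydrolysis of the alkenyl triflate, may outrun closure of the 11-membered ring. Fallback, from 9 back to 11, closes the ring by a Nozaki–Hiyama–Kishi reaction instead. Ketone 9 is hydroborated at its monosubstituted vinyl group (9-BBN; NaBO3) to keto alcohol F9 and oxidised (Dess–Martin periodinane) to keto aldehyde F10. CrCl2 with catalytic NiCl2 (DMSO/THF, high dilution) should couple the alkenyl triflate with the aldehyde to give the macrocyclic hydroxy ketone F11. Its methyl carbonate F12 (ClCO2Me, pyridine) undergoes palladium-catalysed 1,4-elimination (Pd(PPh3)4, THF, reflux) through the π-allyl complex to dienone F13. Corey–Bakshi–Shibata reduction as in step 7 then gives 11.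

Further compounds
F1 | step 10 | O-[(1S,2R,4Z,8E)-2-({[tert-butyl(diphenyl)silyl]oxy}methyl)-2,9-dimethyl-5-[(tributylstannyl)methyl]cycloundeca-4,8-dien-1-yl] S-methyl dithiocarbonate | CSC(=S)O[C@H]1CC/C(C)=C/CC/C(C[Sn](CCCC)(CCCC)CCCC)=C/C[C@]1(C)CO[Si](c2ccccc2)(c2ccccc2)C(C)(C)C
F2 | step 16 | 1-[(1S,4E,9R,11S)-4,11-dimethyl-8-methylidenebicyclo[7.2.0]undec-4-en-11-yl]ethan-1-ol (both carbinol epimers) | C=C1CC/C=C(\C)CC[C@H]2[C@H]1C[C@]2(C)C(C)O
F3 | step 16 | 1-[(1S,4E,9R,11S)-4,11-dimethyl-8-methylidenebicyclo[7.2.0]undec-4-en-11-yl]ethan-1-one | C=C1CC/C=C(\C)CC[C@H]2[C@H]1C[C@]2(C)C(C)=O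
F4 | step 16 | (2R,3E)-2-hydroperoxy-4-iodo-2-methylbut-3-en-1-ol | I/C=C/[C@](C)(CO)OO
F5 | step 16 | triethyl{[(2R,3E)-4-iodo-2-methyl-2-(triethylsilylperoxy)but-3-en-1-yl]oxy}silane | I/C=C/[C@](C)(CO[Si](CC)(CC)CC)OO[Si](CC)(CC)CC
F6 | step 16 | (2S)-2-methyl-3-(triethylsilyloxy)-2-(triethylsilylperoxy)propanal | O=C[C@](C)(CO[Si](CC)(CC)CC)OO[Si](CC)(CC)CC
F7 | step 16 | (4S)-3-hydroxy-4-methyl-1-[(1S,4E,9R,11S)-4,11-dimethyl-8-methylidenebicyclo[7.2.0]undec-4-en-11-yl]-5-(triethylsilyloxy)-4-(triethylsilylperoxy)pentan-1-one (both carbinol epimers) | C=C1CC/C=C(\C)CC[C@H]2[C@H]1C[C@]2(C)C(=O)CC(O)[C@](C)(CO[Si](CC)(CC)CC)OO[Si](CC)(CC)CC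
F8 | step 16 | (2E,4R)-4-methyl-1-[(1S,4E,9R,11S)-4,11-dimethyl-8-methylidenebicyclo[7.2.0]undec-4-en-11-yl]-5-(triethylsilyloxy)-4-(triethylsilylperoxy)pent-2-en-1-one | C=C1CC/C=C(\C)CC[C@H]2[C@H]1C[C@]2(C)C(=O)/C=C/[C@](C)(CO[Si](CC)(CC)CC)OO[Si](CC)(CC)CC
F9 | step 8 | (5E,10R)-10-({[tert-butyl(diphenyl)silyl]oxy}methyl)-12-hydroxy-6,10-dimethyl-9-oxododeca-1,5-dien-2-yl trifluoromethanesulfonate | O=C(CC/C(C)=C/CCC(=C)OS(=O)(=O)C(F)(F)F)[C@@](C)(CO[Si](c1ccccc1)(c1ccccc1)C(C)(C)C)CCO
F10 | step 8 | (5E,10R)-10-({[tert-butyl(diphenyl)silyl]oxy}methyl)-6,10-dimethyl-9,12-dioxododeca-1,5-dien-2-yl trifluoromethanesulfonate | O=C(CC/C(C)=C/CCC(=C)OS(=O)(=O)C(F)(F)F)[C@@](C)(CO[Si](c1ccccc1)(c1ccccc1)C(C)(C)C)CC=O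
F11 | step 8 | (2R,8E)-2-({[tert-butyl(diphenyl)silyl]oxy}methyl)-4-hydroxy-2,9-dimethyl-5-methylidenecycloundec-8-en-1-one (both carbinol epimers) | O=C1CC/C(C)=C/CCC(=C)C(O)C[C@]1(C)CO[Si](c2ccccc2)(c2ccccc2)C(C)(C)C
F12 | step 8 | (3R,8E)-3-({[tert-butyl(diphenyl)silyl]oxy}methyl)-3,9-dimethyl-5-methylidene-2-oxocycloundec-8-en-1-yl... methyl carbonate of F11 at its hydroxyl | O=C1CC/C(C)=C/CCC(=C)C(OC(=O)OC)C[C@]1(C)CO[Si](c2ccccc2)(c2ccccc2)C(C)(C)C
F13 | step 8 | (2R,3E,8E)-2-({[tert-butyl(diphenyl)silyl]oxy}methyl)-2,9-dimethyl-5-methylidenecycloundeca-3,8-dien-1-one | O=C1CC/C(C)=C/CCC(=C)/C=C/[C@]1(C)CO[Si](c2ccccc2)(c2ccccc2)C(C)(C)C
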